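**Retrosynthetic overview**

1. Target 21 comes from octamethyl ether 20 by global O-demethylation; 20 comes from bis(Weinreb amide) 17 and two equivalents of 2-lithio-1,3-dimethoxybenzene, which install both 2,6-dioxygenated benzoyl ends at once.
2. The strategy rests on ring B (C1'–C6'): its two carbon substituents are ortho (C1' bonded to C5 of catechol ring A, C6' bearing the chain), its two oxygens sit on the opposite pair C3'/C4', and the benzylic chain carbon on C6' can be a ketone that is later reduced to CH2.
3. Ring B is therefore cut at C1'–C2' and C5'–C6' into aryl alkynyl ketone 12 (supplying C1', C6' and the chain) and 2,3-dimethoxybuta-1,3-diene 13 (supplying C2'–C5' with both oxygens); the [4+2] adduct 14 is dehydrogenated to the veratrole.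
4. Ynone 12 comes from terminal alkyne 9 and the half-ester chloride 11 of azelaic acid; 9 comes from 3-bromo-4,5-dimethoxybenzaldehyde 3 by Wittig chain extension, diimide reduction and Sonogashira ethynylation.
5. Ring order: ring A and the two resorcinol rings are purchased arenes; ring B is the only ring built (step 8) and is aromatised in step 9.

Key step: step 8

Assumption: the target has no stereocentre and its biaryl axis, with only two ortho substituents, rotates freely, so no stereocontrol is planned; 2,3-dimethoxybuta-1,3-diene is taken as a purchasable reagent; in the systematic biphenyl names ring A is the unprimed ring and ring B the primed ring.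

**Route**

Step 1
Reactants: 1 methyl 8-bromooctanoate
Product: 2 (8-methoxy-8-oxooctyl)triphenylphosphonium bromide
Conditions: PPh3 (1.1 equiv), MeCN, reflux
Reagents that add atoms: triphenylphosphine, c1ccc(cc1)P(c1ccccc1)c1ccccc1
Why: SN2 quaternisation of triphenylphosphine by an unhindered primary alkyl bromide should be clean, the methyl ester being inert.

Step 2
Reactants: 2 (8-methoxy-8-oxooctyl)triphenylphosphonium bromide; 3 3-bromo-4,5-dimethoxybenzaldehyde
Product: 5 methyl (Z)-9-(3-bromo-4,5-dimethoxyphenyl)non-8-enoate, via phosphonium ylide 4 (not isolated)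
Conditions: NaN(SiMe3)2 (1.05 equiv), THF, −78 → 0 °C; then 3, −78 °C → rt
Reagents that add atoms: none
Why: Wittig olefination of an aromatic aldehyde with a non-stabilised ylide generated cold by a non-nucleophilic amide base, so the ester is not attacked; the alkene is expected mainly Z with some E, which is irrelevant because the double bond is saturated in step 3.

Step 3
Reactants: 5 methyl (Z)-9-(3-bromo-4,5-dimethoxyphenyl)non-8-enoate
Product: 6 methyl 9-(3-bromo-4,5-dimethoxyphenyl)nonanoate
Conditions: TsNHNH2 (6 equiv), NaOAc (6 equiv), THF/H2O, reflux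
Reagents that add atoms: none
Why: diimide reduction transfers H2 to the disubstituted C=C in a concerted syn fashion and leaves the aryl bromide, which palladium-catalysed hydrogenation could cleave, and the ester untouched.

Step 4
Reactants: 6 methyl 9-(3-bromo-4,5-dimethoxyphenyl)nonanoate; 7 ethynyltrimethylsilane
Product: 8 methyl 9-{3,4-dimethoxy-5-[(trimethylsilyl)ethynyl]phenyl}nonanoate
Conditions: PdCl2(PPh3)2 (5 mol %), CuI (5 mol %), Et3N/DMF, 80 °C, sealed tube
Reagents that add atoms: none
Why: Sonogashira coupling, in which zerovalent palladium inserts into the Ar–Br bond (heating compensates for the ortho methoxy group) and the copper acetylide transmetallates; the silyl cap prevents double arylation.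

Step 5
Reactants: 8 methyl 9-{3,4-dimethoxy-5-[(trimethylsilyl)ethynyl]phenyl}nonanoate
Product: 9 methyl 9-(3-ethynyl-4,5-dimethoxyphenyl)nonanoate
Conditions: K2CO3 (0.2 equiv), MeOH, rt
Reagents that add atoms: none
Why: methoxide-induced protodesilylation of the alkynylsilane is fast at room temperature, and transesterification of a methyl ester in methanol is degenerate.

Step 6
Reactants: 10 9-methoxy-9-oxononanoic acid (monomethyl azelate)
Product: 11 methyl 9-chloro-9-oxononanoate
Conditions: (COCl)2 (1.5 equiv), DMF (cat.), CH2Cl2, 0 °C → rt; evaporate, use crude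
Reagents that add atoms: oxalyl chloride, ClC(=O)C(Cl)=O
Why: acid chloride formation through the Vilsmeier-type chloroiminium catalyst converts only the free acid, and the by-products are gases.

Step 7
Reactants: 9 methyl 9-(3-ethynyl-4,5-dimethoxyphenyl)nonanoate; 11 methyl 9-chloro-9-oxononanoate
Product: 12 methyl 11-[2,3-dimethoxy-5-(9-methoxy-9-oxononyl)phenyl]-9-oxoundec-10-ynoate
Conditions: PdCl2(PPh3)2 (2 mol %), CuI (4 mol %), Et3N (1.5 equiv), THF, rt
Reagents that add atoms: none
Why: acyl Sonogashira coupling, in which zerovalent palladium inserts into the C–Cl bond of the acid chloride at room temperature and the copper acetylide transmetallates, gives the ynone without a lithium acetylide that would attack the two esters.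

Step 8
Reactants: 12 methyl 11-[2,3-dimethoxy-5-(9-methoxy-9-oxononyl)phenyl]-9-oxoundec-10-ynoate; 13 2,3-dimethoxybuta-1,3-diene
Product: 14 methyl 9-{2-[2,3-dimethoxy-5-(9-methoxy-9-oxononyl)phenyl]-4,5-dimethoxycyclohexa-1,4-dien-1-yl}-9-oxononanoate
Conditions: 13 (5 equiv), BHT (cat.), toluene, 140 °C, sealed tube, Ar; concentrate, use crude
Reagents that add atoms: none
Why: thermal normal-electron-demand Diels–Alder reaction in which the s-cis diene, its HOMO raised by the two methoxy groups, adds suprafacially across the C10≡C11 triple bond of 12, whose LUMO is lowered by the conjugated C9 ketone, forming C1'–C2' and C5'–C6' in one concerted event. The closest known reaction type is the cycloaddition of 2,3-dialkoxybutadienes with acetylenic ketones and esters to give 1,2-dialkoxycyclohexa-1,4-dienes. Ring B is closed as a six-membered carbocycle by intermolecular [4+2] annulation, four carbons coming from the diene and two from the alkyne, not by end-to-end cyclisation of a chain. No stereocentre is created, since every new ring carbon is sp2 or CH2. The step needs chemoselectivity for the conjugated alkyne over the ester and ketone carbonyls, a single addition, and survival of the acid-labile enol ethers. The C2-symmetric diene removes any regiochemical question, the tetrasubstituted enone C=C of 14 is too hindered to add a second diene, and acid-free, radical-inhibited conditions with excess diene protect the diene and the adduct.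

Step 9
Reactants: 14 methyl 9-{2-[2,3-dimethoxy-5-(9-methoxy-9-oxononyl)phenyl]-4,5-dimethoxycyclohexa-1,4-dien-1-yl}-9-oxononanoate
Product: 15 methyl 9-[2,3,4',5'-tetramethoxy-5-(9-methoxy-9-oxononyl)-[1,1'-biphenyl]-2'-yl]-9-oxononanoate
Conditions: DDQ (1.1 equiv), toluene, 0 °C → rt
Reagents that add atoms: none
Why: quinone dehydrogenation, in which DDQ abstracts hydride from a doubly allylic CH2 next to an enol ether carbon and proton loss follows, is driven by aromatisation and should be much faster than any benzylic oxidation.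

Step 10
Reactants: 15 methyl 9-[2,3,4',5'-tetramethoxy-5-(9-methoxy-9-oxononyl)-[1,1'-biphenyl]-2'-yl]-9-oxononanoate
Product: 16 dimethyl 9,9'-(2,3,4',5'-tetramethoxy-[1,1'-biphenyl]-2',5-diyl)dinonanoate
Conditions: Et3SiH (10 equiv), CF3CO2H, 0 °C → rt
Reagents that add atoms: none
Why: ionic hydrogenation, in which the protonated aryl ketone takes hydride from the silane, the resulting benzylic oxygen function ionises to a cation stabilised by the para methoxy group and a second hydride is delivered; esters and aryl ethers are inert, and the large excess of silane is meant to outrun capture of the cation by ring A.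

Step 11
Reactants: 16 dimethyl 9,9'-(2,3,4',5'-tetramethoxy-[1,1'-biphenyl]-2',5-diyl)dinonanoate
Product: 17 9,9'-(2,3,4',5'-tetramethoxy-[1,1'-biphenyl]-2',5-diyl)bis(N-methoxy-N-methylnonanamide)
Conditions: MeNH(OMe)·HCl (6 equiv), i-PrMgCl (12 equiv), THF, −20 → 0 °C
Reagents that add atoms: N,O-dimethylhydroxylamine hydrochloride, CNOC.Cl
Why: direct aminolysis of unhindered methyl esters by the chloromagnesium amide of N,O-dimethylhydroxylamine is a standard Weinreb amide synthesis, and at low temperature the Grignard base does not add to the ester.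

Step 12
Reactants: 17 9,9'-(2,3,4',5'-tetramethoxy-[1,1'-biphenyl]-2',5-diyl)bis(N-methoxy-N-methylnonanamide); 18 1,3-dimethoxybenzene
Product: 20 9,9'-(2,3,4',5'-tetramethoxy-[1,1'-biphenyl]-2',5-diyl)bis[1-(2,6-dimethoxyphenyl)nonan-1-one], via 2,6-dimethoxyphenyllithium 19 (not isolated)
Conditions: 18 (6 equiv), n-BuLi (5.5 equiv), THF, 0 °C → rt; then 17, −78 → 0 °C; aq NH4Cl
Reagents that add atoms: none
Why: directed ortho-lithiation of 1,3-dimethoxybenzene at C2 between the two methoxy groups, then Weinreb ketone synthesis, in which the chelated tetrahedral lithium adduct survives until work-up and so prevents over-addition at both chain ends.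

Step 13
Reactants: 20 9,9'-(2,3,4',5'-tetramethoxy-[1,1'-biphenyl]-2',5-diyl)bis[1-(2,6-dimethoxyphenyl)nonan-1-one]
Product: 21 9,9'-(2,3,4',5'-tetrahydroxy-[1,1'-biphenyl]-2',5-diyl)bis[1-(2,6-dihydroxyphenyl)nonan-1-one]
Conditions: BBr3 (16 equiv), CH2Cl2, −78 °C → rt, Ar; then H2O, 0 °C
Reagents that add atoms: none
Why: Lewis-acid ether cleavage, in which boron coordinates each aryl methyl ether and bromide attacks the methyl group (assisted at the four ketone-flanking ethers by carbonyl chelation), should remove all eight methyl groups; hydrolysis of the aryl borates on work-up releases the octaphenol.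

**Compound list**

1 | methyl 8-bromooctanoate | COC(=O)CCCCCCCBr | starting material
2 | (8-methoxy-8-oxooctyl)triphenylphosphonium bromide | COC(=O)CCCCCCC[P+](c1ccccc1)(c1ccccc1)c1ccccc1.[Br-] | intermediate
3 | 3-bromo-4,5-dimethoxybenzaldehyde | COc1cc(C=O)cc(Br)c1OC | starting material
4 | methyl 8-(triphenylphosphoranylidene)octanoate (phosphonium ylide) | COC(=O)CCCCCCC=P(c1ccccc1)(c1ccccc1)c1ccccc1 | intermediate
5 | methyl (Z)-9-(3-bromo-4,5-dimethoxyphenyl)non-8-enoate (Z isomer drawn; E isomer may accompany it and is carried on) | COC(=O)CCCCCC/C=C\c1cc(OC)c(OC)c(Br)c1 | intermediate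
6 | methyl 9-(3-bromo-4,5-dimethoxyphenyl)nonanoate | COC(=O)CCCCCCCCc1cc(OC)c(OC)c(Br)c1 | intermediate
7 | ethynyltrimethylsilane | C#C[Si](C)(C)C | starting material
8 | methyl 9-{3,4-dimethoxy-5-[(trimethylsilyl)ethynyl]phenyl}nonanoate | COC(=O)CCCCCCCCc1cc(OC)c(OC)c(C#C[Si](C)(C)C)c1 | intermediate
9 | methyl 9-(3-ethynyl-4,5-dimethoxyphenyl)nonanoate | COC(=O)CCCCCCCCc1cc(OC)c(OC)c(C#C)c1 | intermediate
10 | 9-methoxy-9-oxononanoic acid (monomethyl azelate) | COC(=O)CCCCCCCC(=O)O | starting material
11 | methyl 9-chloro-9-oxononanoate | COC(=O)CCCCCCCC(=O)Cl | intermediate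
12 | methyl 11-[2,3-dimethoxy-5-(9-methoxy-9-oxononyl)phenyl]-9-oxoundec-10-ynoate | COc1cc(CCCCCCCCC(=O)OC)cc(C#CC(=O)CCCCCCCC(=O)OC)c1OC | intermediate
13 | 2,3-dimethoxybuta-1,3-diene | C=C(OC)C(OC)=C | starting material
14 | methyl 9-{2-[2,3-dimethoxy-5-(9-methoxy-9-oxononyl)phenyl]-4,5-dimethoxycyclohexa-1,4-dien-1-yl}-9-oxononanoate | COC1=C(OC)CC(C(=O)CCCCCCCC(=O)OC)=C(c2cc(CCCCCCCCC(=O)OC)cc(OC)c2OC)C1 | intermediate
15 | methyl 9-[2,3,4',5'-tetramethoxy-5-(9-methoxy-9-oxononyl)-[1,1'-biphenyl]-2'-yl]-9-oxononanoate | COc1cc(C(=O)CCCCCCCC(=O)OC)c(-c2cc(CCCCCCCCC(=O)OC)cc(OC)c2OC)cc1OC | intermediate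
16 | dimethyl 9,9'-(2,3,4',5'-tetramethoxy-[1,1'-biphenyl]-2',5-diyl)dinonanoate | COc1cc(CCCCCCCCC(=O)OC)c(-c2cc(CCCCCCCCC(=O)OC)cc(OC)c2OC)cc1OC | intermediate
17 | 9,9'-(2,3,4',5'-tetramethoxy-[1,1'-biphenyl]-2',5-diyl)bis(N-methoxy-N-methylnonanamide) | COc1cc(CCCCCCCCC(=O)N(C)OC)c(-c2cc(CCCCCCCCC(=O)N(C)OC)cc(OC)c2OC)cc1OC | intermediate
18 | 1,3-dimethoxybenzene | COc1cccc(OC)c1 | starting material
19 | 2,6-dimethoxyphenyllithium | [Li]c1c(OC)cccc1OC | intermediate
20 | 9,9'-(2,3,4',5'-tetramethoxy-[1,1'-biphenyl]-2',5-diyl)bis[1-(2,6-dimethoxyphenyl)nonan-1-one] | COc1cc(CCCCCCCCC(=O)c2c(OC)cccc2OC)c(-c2cc(CCCCCCCCC(=O)c3c(OC)cccc3OC)cc(OC)c2OC)cc1OC | intermediate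
21 | 9,9'-(2,3,4',5'-tetrahydroxy-[1,1'-biphenyl]-2',5-diyl)bis[1-(2,6-dihydroxyphenyl)nonan-1-one] (CNP0305015.0) | O=C(CCCCCCCCc1cc(O)c(O)c(-c2cc(O)c(O)cc2CCCCCCCCC(=O)c2c(O)cccc2O)c1)c1c(O)cccc1O | target

**Step count**

Total: 13 steps. Longest linear sequence: 12 steps (steps 1–5 and 7–13, from methyl 8-bromooctanoate); step 6 is a one-step side branch.

**Steps most likely to fail**

Step 8 (Diels–Alder). The cycloaddition to the β-aryl ynone may be slower than thermal polymerisation or adventitious hydrolysis of the diene, or the bis(enol ether) adduct may be lost by hydrolysis or methanol elimination at the temperature required. In that case ring B would be brought in as a preformed arene and the biaryl bond made by cross-coupling. The fallback sets out from bromide 6 (with acid chloride 11) and comes back to the route at 15. Bromide 6 would be borylated under Miyaura conditions (bis(pinacolato)diboron, PdCl2(dppf), KOAc, dioxane, 90 °C) to methyl 9-[3,4-dimethoxy-5-(4,4,5,5-tetramethyl-1,3,2-dioxaborolan-2-yl)phenyl]nonanoate F1. Commercial 4-bromo-1,2-dimethoxybenzene (COc1ccc(Br)cc1OC) would undergo Friedel–Crafts acylation with 11 (AlCl3, CH2Cl2, 0 °C), para to the C2 methoxy group, to give methyl 9-(2-bromo-4,5-dimethoxyphenyl)-9-oxononanoate F2. Suzuki–Miyaura coupling of F1 with F2 (Pd(OAc)2, SPhos, K3PO4, toluene/H2O, 90 °C) should then give 15 directly.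

Step 10 (ionic hydrogenation). The benzylic cation may be captured by C6 of ring A, which is para to a methoxy group, in a Friedel–Crafts ring closure to a 9-alkylfluorene before hydride arrives, or the reduction may stall at the alcohol stage. The fallback replaces the cationic reduction by an anionic one; it sets out from 15 and comes back at 16. Saponification (LiOH, THF/H2O, rt) would give 9-[5-(8-carboxyoctyl)-2,3,4',5'-tetramethoxy-[1,1'-biphenyl]-2'-yl]-9-oxononanoic acid F3. Wolff–Kishner reduction in the Huang-Minlon manner (N2H4·H2O, KOH, diethylene glycol, 130 then 200 °C) would pass through 9-[5-(8-carboxyoctyl)-2,3,4',5'-tetramethoxy-[1,1'-biphenyl]-2'-yl]-9-hydrazinylidenenonanoic acid F4 to 9,9'-(2,3,4',5'-tetramethoxy-[1,1'-biphenyl]-2',5-diyl)dinonanoic acid F5. Fischer esterification (MeOH, H2SO4 cat., reflux) should return 16.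

Step 12 (double aryllithium addition). The hindered, basic aryllithium may deprotonate the amide α-position or trigger base-induced N–O cleavage with loss of formaldehyde instead of adding, on one or both arms. The fallback moves the C–C bond formation to the aldehyde oxidation level; it sets out from 17 and comes back at 20. Reduction with i-Bu2AlH (THF, −78 °C) would give 9,9'-(2,3,4',5'-tetramethoxy-[1,1'-biphenyl]-2',5-diyl)dinonanal F6. Addition of 19 (THF, −78 °C) should give 9,9'-(2,3,4',5'-tetramethoxy-[1,1'-biphenyl]-2',5-diyl)bis[1-(2,6-dimethoxyphenyl)nonan-1-ol] F7 as a mixture of stereoisomers at the two carbinol carbons, which is of no consequence. Oxidation with Dess–Martin periodinane (CH2Cl2, NaHCO3, rt) should then give 20.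

**Further compounds**

F1 | step 8 | methyl 9-[3,4-dimethoxy-5-(4,4,5,5-tetramethyl-1,3,2-dioxaborolan-2-yl)phenyl]nonanoate | COC(=O)CCCCCCCCc1cc(OC)c(OC)c(B2OC(C)(C)C(C)(C)O2)c1
F2 | step 8 | methyl 9-(2-bromo-4,5-dimethoxyphenyl)-9-oxononanoate | COC(=O)CCCCCCCC(=O)c1cc(OC)c(OC)cc1Br
F3 | step 10 | 9-[5-(8-carboxyoctyl)-2,3,4',5'-tetramethoxy-[1,1'-biphenyl]-2'-yl]-9-oxononanoic acid | COc1cc(C(=O)CCCCCCCC(=O)O)c(-c2cc(CCCCCCCCC(=O)O)cc(OC)c2OC)cc1OC
F4 | step 10 | 9-[5-(8-carboxyoctyl)-2,3,4',5'-tetramethoxy-[1,1'-biphenyl]-2'-yl]-9-hydrazinylidenenonanoic acid | COc1cc(C(=NN)CCCCCCCC(=O)O)c(-c2cc(CCCCCCCCC(=O)O)cc(OC)c2OC)cc1OC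
F5 | step 10 | 9,9'-(2,3,4',5'-tetramethoxy-[1,1'-biphenyl]-2',5-diyl)dinonanoic acid | COc1cc(CCCCCCCCC(=O)O)c(-c2cc(CCCCCCCCC(=O)O)cc(OC)c2OC)cc1OC
F6 | step 12 | 9,9'-(2,3,4',5'-tetramethoxy-[1,1'-biphenyl]-2',5-diyl)dinonanal | COc1cc(CCCCCCCCC=O)c(-c2cc(CCCCCCCCC=O)cc(OC)c2OC)cc1OC
F7 | step 12 | 9,9'-(2,3,4',5'-tetramethoxy-[1,1'-biphenyl]-2',5-diyl)bis[1-(2,6-dimethoxyphenyl)nonan-1-ol] (mixture of stereoisomers) | COc1cc(CCCCCCCCC(O)c2c(OC)cccc2OC)c(-c2cc(CCCCCCCCC(O)c3c(OC)cccc3OC)cc(OC)c2OC)cc1OC
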